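**Retrosynthetic overview**

1. Eudesmane numbering is used: ring A = C1–C5, C10; ring B = C5–C10; CH3 on C4 and on C10; side chain C11–C13 on C7. Late disconnections: the methyl acrylate comes from α-methylenation and oxidation of a C11–C12 aldehyde arm carried as its dimethyl acetal, the 3β-ester from Luche reduction and Yamaguchi acylation of a C3 enone, and the 8β-acetate from bulky-hydride reduction of a C8 ketone.
2. Core disconnection: C3–C4 and C5–C10 are cut together. The 4-methyl-Δ4-octalin-3,8-dione becomes a monocyclic (R)-2-methylcyclobutanone whose quaternary carbon carries the chain C9H2–C8(=O)–C7H(arm)–C6H2–C≡C–CH3.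
3. Enabling feature: in ring A the ketone carbon C3 and the quaternary carbon C10 flank the C4(CH3)=C5 double bond and are joined on the other side only by C1–C2. Ring A is therefore a cyclobutanone (C3, C2, C1, C10) whose acyl–alkyl bond has taken up a but-2-yne unit (C4≡C5); because C5 is tied to C10 by the four-atom chain C6–C9, the same insertion closes ring B.
4. Ring order: the four-membered ring first (photochemical Wolff ring contraction; quaternary C10 by palladium-catalysed decarboxylative asymmetric allylation), then the chain (aldol, oxidation, Krapcho), then rings A and B together. C7, C8 and C3 are set afterwards under control of C10.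

Key step: step 10

Assumption: the enantiomer of the electron-poor tert-butyl-PHOX ligand of step 4 that leads to the (R)-ketone 6 can be assigned by a test reaction; compounds 1, 8, 9 and 19 are taken as purchasable.

**Route**

Step 1
Reactants: 1 cyclopentane-1,3-dione
Product: 2 2-diazocyclopentane-1,3-dione
Conditions: 4-acetamidobenzenesulfonyl azide, Et3N, MeCN, 0 °C to rt
Reagents that add atoms: 4-acetamidobenzenesulfonyl azide, CC(=O)Nc1ccc(cc1)S(=O)(=O)N=[N+]=[N-]
Why: Regitz diazo transfer to the doubly activated methylene of a cyclic 1,3-diketone is routine and creates no stereocentre.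

Step 2
Reactants: 2 2-diazocyclopentane-1,3-dione
Product: 4 prop-2-en-1-yl 2-oxocyclobutane-1-carboxylate, via acyl ketene 3 (not isolated)
Conditions: hν (300 nm), allyl alcohol, CH2Cl2, rt
Reagents that add atoms: allyl alcohol, C=CCO
Why: Photochemical Wolff rearrangement contracts the ring to the acyl ketene, which the alcohol traps as the β-keto ester, so the strained ketone that later drives the key step is made here.

Step 3
Reactants: 4 prop-2-en-1-yl 2-oxocyclobutane-1-carboxylate
Product: 5 prop-2-en-1-yl 1-methyl-2-oxocyclobutane-1-carboxylate (racemic)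
Conditions: MeI, K2CO3, acetone, rt
Reagents that add atoms: iodomethane, CI
Why: C-Alkylation of a β-keto ester enolate (SN2) should be clean, and the racemic centre it forms is erased in step 4.

Step 4
Reactants: 5 prop-2-en-1-yl 1-methyl-2-oxocyclobutane-1-carboxylate
Product: 6 (2R)-2-methyl-2-(prop-2-en-1-yl)cyclobutan-1-one
Conditions: Pd2(pmdba)3 (pmdba = 4,4'-dimethoxydibenzylideneacetone, 2.5 mol%), 4-tert-butyl-2-[2-(bis(4-(trifluoromethyl)phenyl)phosphanyl)-5-(trifluoromethyl)phenyl]-4,5-dihydrooxazole (6 mol%, enantiomer giving (R)-6), toluene, 20 °C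
Reagents that add atoms: none
Why: Palladium-catalysed decarboxylative asymmetric allylic alkylation (Tsuji–Trost type) of allyl β-keto esters is established for cyclobutanones; the racemic ester converges through the achiral enolate and the chiral P,N ligand on the allylpalladium enolate ion pair (from zerovalent palladium) fixes the quaternary centre that becomes C10.

Step 5
Reactants: 6 (2R)-2-methyl-2-(prop-2-en-1-yl)cyclobutan-1-one
Product: 7 2-[(1R)-1-methyl-2-oxocyclobutyl]acetaldehyde
Conditions: O3, CH2Cl2, −78 °C; then PPh3, −78 °C to rt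
Reagents that add atoms: ozone, [O-][O+]=O
Why: Ozonolysis with reductive work-up cleaves the only alkene and leaves the quaternary centre untouched.

Step 6
Reactants: 8 methyl 4,4-dimethoxybutanoate; 9 1-bromobut-2-yne
Product: 10 methyl 2-(2,2-dimethoxyethyl)hex-4-ynoate (racemic)
Conditions: LiN(i-Pr)2, THF, −78 °C; then 9, DMPU, −78 to −20 °C
Reagents that add atoms: none
Why: Ester enolate alkylation (SN2) with a reactive propargylic bromide; the new centre (later C7) is deliberately racemic because it is equilibrated after the key step.

Step 7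
Reactants: 10 methyl 2-(2,2-dimethoxyethyl)hex-4-ynoate; 7 2-[(1R)-1-methyl-2-oxocyclobutyl]acetaldehyde
Product: 11 methyl 2-(2,2-dimethoxyethyl)-2-{1-hydroxy-2-[(1R)-1-methyl-2-oxocyclobutyl]ethyl}hex-4-ynoate (mixture of diastereomers at the two new centres)
Conditions: LiN(i-Pr)2, THF, −78 °C; then 7, −78 °C; AcOH quench at −78 °C
Reagents that add atoms: none
Why: Crossed aldol addition of the preformed lithium ester enolate to the aldehyde, which is far more electrophilic than the hindered α-quaternary ketone; both new centres are removed again in steps 8 to 10.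

Step 8
Reactants: 11 aldol adduct
Product: 12 methyl 2-(2,2-dimethoxyethyl)-2-{2-[(1R)-1-methyl-2-oxocyclobutyl]acetyl}hex-4-ynoate
Conditions: Dess–Martin periodinane, pyridine, CH2Cl2, 0 °C to rt
Reagents that add atoms: none
Why: Dess–Martin oxidation of the secondary alcohol under buffered, base-free conditions should avoid retro-aldol cleavage and spare the acetal.

Step 9
Reactants: 12 β-keto ester
Product: 13 (2R)-2-[3-(2,2-dimethoxyethyl)-2-oxohept-5-yn-1-yl]-2-methylcyclobutan-1-one (both epimers at the chain CH)
Conditions: LiCl, H2O, DMSO, 130 °C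
Reagents that add atoms: none
Why: Krapcho dealkoxycarbonylation (chloride SN2 at the ester methyl, then loss of CO2) works on α,α-disubstituted β-keto esters under neutral conditions that should leave the acetal and the four-membered ketone intact.

Step 10
Reactants: 13 (2R)-2-[3-(2,2-dimethoxyethyl)-2-oxohept-5-yn-1-yl]-2-methylcyclobutan-1-one
Product: 15 7β-(2,2-dimethoxyethyl)-4,10β-dimethyl-Δ4-octalin-3,8-dione [(4aR,7R)-7-(2,2-dimethoxyethyl)-1,4a-dimethyl-4,4a,7,8-tetrahydronaphthalene-2,6(3H,5H)-dione], via C7-epimeric enedione 14 (not isolated)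
Conditions: [Rh(C2H4)2Cl]2 (5 mol%), P[3,5-(CF3)2C6H3]3 (20 mol%), 1,4-dioxane, 130 °C; then NaOMe (0.2 equiv), MeOH, rt
Reagents that add atoms: none
Why: Monovalent rhodium cleaves the acyl–C(quaternary) bond of the strained four-membered ketone, the tethered alkyne inserts syn into the Rh–C10 bond and C(acyl)–C(alkenyl) reductive elimination releases the cyclohexenone; NaOMe then equilibrates C7 in the same pot. The closest known reaction is the rhodium-catalysed intramolecular cut-and-sew coupling of cyclobutanones with alkynes tethered at the α-carbon, which gives cyclohexenone-fused bicycles. Ring B closes by 6-exo-dig carbometalation (C10 onto C5) and ring A by two-carbon ring expansion of the cyclobutanone, that is, reductive elimination of C3–C4 from a seven-membered rhodacycle. No stereocentre is created at C10: the centre set in step 4 is transferred with retention, since oxidative addition and migratory insertion both retain configuration at the migrating carbon, while C7 is set by thermodynamic control, the side chain going equatorial (β) on the chair of ring B. The step needs site selectivity for the more substituted proximal C–C bond and chemoselectivity over the C8 ketone and over CO loss; the tether secures the first (only coupling at the substituted α-carbon reaches the alkyne through a six-membered ring), ring strain the second (the acyclic ketone has none), and a small electron-poor phosphine with fast intramolecular alkyne capture is relied on for the third. Syn insertion places C3 and C10 cis on the new C4=C5 bond, as ring A demands, and the alkyne methyl becomes the C4 methyl.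

Step 11
Reactants: 15 7β-(2,2-dimethoxyethyl)-4,10β-dimethyl-Δ4-octalin-3,8-dione
Product: 16 8β-hydroxy-7β-(2,2-dimethoxyethyl)-4,10β-dimethyl-Δ4-octalin-3-one
Conditions: LiBH(s-Bu)3 (L-Selectride, 1.1 equiv), THF, −78 °C; aqueous work-up
Reagents that add atoms: none
Why: Diastereoselective ketone reduction with a bulky trialkylborohydride: hydride should attack the saturated ketone equatorially from the α face, away from the axial C10 methyl, giving the axial 8β-alcohol cis to the C7 chain, while the tetrasubstituted enone reacts much more slowly at this temperature.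

Step 12
Reactants: 16 8β-hydroxy enone
Product: 17 8β-acetoxy-7β-(2,2-dimethoxyethyl)-4,10β-dimethyl-Δ4-octalin-3-one
Conditions: Ac2O, DMAP, Et3N, CH2Cl2, rt
Reagents that add atoms: acetic anhydride, CC(=O)OC(C)=O
Why: DMAP-catalysed acylation caps the 8β-oxygen before C12 is ever raised to the acid level, so that lactonisation onto C12 cannot occur later.

Step 13
Reactants: 17 8β-acetoxy enone
Product: 18 8β-acetoxy-3β-hydroxy-7β-(2,2-dimethoxyethyl)-4,10β-dimethyl-Δ4-octalin
Conditions: NaBH4, CeCl3·7H2O, MeOH, −40 °C
Reagents that add atoms: none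
Why: Luche 1,2-reduction: axial hydride attack from the α face, opposite the C10 methyl, should give the pseudo-equatorial 3β-alcohol, as is usual for 4-methyl-Δ4-3-keto decalins.

Step 14
Reactants: 18 3β-alcohol; 19 (E)-3-methylpent-2-enoic acid
Product: 20 8β-acetoxy-3β-[(E)-3-methylpent-2-enoyloxy]-7β-(2,2-dimethoxyethyl)-4,10β-dimethyl-Δ4-octalin
Conditions: 19, 2,4,6-trichlorobenzoyl chloride, Et3N, THF, rt; then 18, DMAP, toluene, rt
Reagents that add atoms: none
Why: Yamaguchi esterification (mixed anhydride, DMAP acyl transfer) acylates hindered secondary alcohols without touching the carbinol centre, so the 3β configuration is kept and the E geometry comes from the acid.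

Step 15
Reactants: 20 acetal diester
Product: 21 the corresponding C12 aldehyde (2-oxoethyl arm on C7)
Conditions: PPTS (cat.), acetone/H2O (4:1), 45 °C
Reagents that add atoms: water, O
Why: Mild acid-catalysed acetal hydrolysis should leave the acetate and the allylic enoate intact.

Step 16
Reactants: 21 aldehyde
Product: 23 α-methylene aldehyde (3-oxoprop-1-en-2-yl group on C7), via Mannich base 22 (not isolated)
Conditions: CH2=NMe2+ I− (Eschenmoser's salt), Et3N, CH2Cl2, rt
Reagents that add atoms: N,N-dimethylmethyleneiminium iodide, C=[N+](C)C.[I-]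
Why: Mannich reaction at the only enolisable CH2 next to the aldehyde followed by β-elimination of dimethylamine (α-methylenation) installs C13 under conditions too mild to affect the esters.

Step 17
Reactants: 23 α-methylene aldehyde
Product: 24 the corresponding acrylic acid (8β-acetoxy-3β-[(E)-3-methylpent-2-enoyloxy]eudesma-4,11(13)-dien-12-oic acid)
Conditions: NaClO2, NaH2PO4, 2-methyl-2-butene, t-BuOH/H2O, 0 °C to rt
Reagents that add atoms: sodium chlorite, [Na+].[O-]Cl=O
Why: Pinnick oxidation converts enals to acrylic acids without touching alkenes, the hypochlorite being scavenged by the added olefin.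

Step 18
Reactants: 24 acrylic acid
Product: 25 target CNP0118541.1, methyl 8β-acetoxy-3β-[(E)-3-methylpent-2-enoyloxy]eudesma-4,11(13)-dien-12-oate
Conditions: Me3SiCHN2, MeOH/toluene (1:4), 0 °C
Reagents that add atoms: trimethylsilyldiazomethane, C[Si](C)(C)C=[N+]=[N-]
Why: O-Methylation of the carboxylic acid by diazomethane generated in situ is neutral, so the acrylate, the acetate and the enoate should survive.

**Compound list**

1 | cyclopentane-1,3-dione | O=C1CCC(=O)C1 | starting material
2 | 2-diazocyclopentane-1,3-dione | [N-]=[N+]=C1C(=O)CCC1=O | intermediate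
3 | (2-oxocyclobutylidene)methanone (acyl ketene) | O=C=C1CCC1=O | intermediate
4 | prop-2-en-1-yl 2-oxocyclobutane-1-carboxylate | C=CCOC(=O)C1CCC1=O | intermediate
5 | prop-2-en-1-yl 1-methyl-2-oxocyclobutane-1-carboxylate (racemic) | C=CCOC(=O)C1(C)CCC1=O | intermediate
6 | (2R)-2-methyl-2-(prop-2-en-1-yl)cyclobutan-1-one | C=CC[C@@]1(C)CCC1=O | intermediate
7 | 2-[(1R)-1-methyl-2-oxocyclobutyl]acetaldehyde | O=CC[C@@]1(C)CCC1=O | intermediate
8 | methyl 4,4-dimethoxybutanoate | COC(=O)CCC(OC)OC | starting material
9 | 1-bromobut-2-yne | CC#CCBr | starting material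
10 | methyl 2-(2,2-dimethoxyethyl)hex-4-ynoate (racemic) | COC(=O)C(CC#CC)CC(OC)OC | intermediate
11 | methyl 2-(2,2-dimethoxyethyl)-2-{1-hydroxy-2-[(1R)-1-methyl-2-oxocyclobutyl]ethyl}hex-4-ynoate (diastereomer mixture) | COC(=O)C(CC#CC)(CC(OC)OC)C(O)C[C@@]1(C)CCC1=O | intermediate
12 | methyl 2-(2,2-dimethoxyethyl)-2-{2-[(1R)-1-methyl-2-oxocyclobutyl]acetyl}hex-4-ynoate (epimers at the quaternary ester carbon) | COC(=O)C(CC#CC)(CC(OC)OC)C(=O)C[C@@]1(C)CCC1=O | intermediate
13 | (2R)-2-[3-(2,2-dimethoxyethyl)-2-oxohept-5-yn-1-yl]-2-methylcyclobutan-1-one (epimers at the chain CH) | CC#CCC(CC(OC)OC)C(=O)C[C@@]1(C)CCC1=O | intermediate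
14 | 7-(2,2-dimethoxyethyl)-4,10β-dimethyl-Δ4-octalin-3,8-dione, C7 epimers | COC(OC)CC1CC2=C(C)C(=O)CC[C@]2(C)CC1=O | intermediate
15 | 7β-(2,2-dimethoxyethyl)-4,10β-dimethyl-Δ4-octalin-3,8-dione, (4aR,7R) | COC(OC)C[C@H]1CC2=C(C)C(=O)CC[C@]2(C)CC1=O | intermediate
16 | 8β-hydroxy-7β-(2,2-dimethoxyethyl)-4,10β-dimethyl-Δ4-octalin-3-one | COC(OC)C[C@H]1CC2=C(C)C(=O)CC[C@]2(C)C[C@H]1O | intermediate
17 | 8β-acetoxy-7β-(2,2-dimethoxyethyl)-4,10β-dimethyl-Δ4-octalin-3-one | COC(OC)C[C@H]1CC2=C(C)C(=O)CC[C@]2(C)C[C@H]1OC(C)=O | intermediate
18 | 8β-acetoxy-3β-hydroxy-7β-(2,2-dimethoxyethyl)-4,10β-dimethyl-Δ4-octalin | COC(OC)C[C@H]1CC2=C(C)[C@@H](O)CC[C@]2(C)C[C@H]1OC(C)=O | intermediate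
19 | (E)-3-methylpent-2-enoic acid | CC/C(C)=C/C(=O)O | starting material
20 | 8β-acetoxy-3β-[(E)-3-methylpent-2-enoyloxy]-7β-(2,2-dimethoxyethyl)-4,10β-dimethyl-Δ4-octalin | COC(OC)C[C@H]1CC2=C(C)[C@@H](OC(=O)/C=C(\C)CC)CC[C@]2(C)C[C@H]1OC(C)=O | intermediate
21 | C12 aldehyde (2-oxoethyl arm on C7), otherwise as 20 | O=CC[C@H]1CC2=C(C)[C@@H](OC(=O)/C=C(\C)CC)CC[C@]2(C)C[C@H]1OC(C)=O | intermediate
22 | Mannich base (3-(dimethylamino)-1-oxopropan-2-yl group on C7, both C11 epimers) | CN(C)CC(C=O)[C@H]1CC2=C(C)[C@@H](OC(=O)/C=C(\C)CC)CC[C@]2(C)C[C@H]1OC(C)=O | intermediate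
23 | α-methylene aldehyde (3-oxoprop-1-en-2-yl group on C7) | C=C(C=O)[C@H]1CC2=C(C)[C@@H](OC(=O)/C=C(\C)CC)CC[C@]2(C)C[C@H]1OC(C)=O | intermediate
24 | 8β-acetoxy-3β-[(E)-3-methylpent-2-enoyloxy]eudesma-4,11(13)-dien-12-oic acid | C=C(C(=O)O)[C@H]1CC2=C(C)[C@@H](OC(=O)/C=C(\C)CC)CC[C@]2(C)C[C@H]1OC(C)=O | intermediate
25 | CNP0118541.1, methyl 8β-acetoxy-3β-[(E)-3-methylpent-2-enoyloxy]eudesma-4,11(13)-dien-12-oate (3S,7R,8R,10R in eudesmane numbering) | C=C(C(=O)OC)[C@H]1CC2=C(C)[C@@H](OC(=O)/C=C(\C)CC)CC[C@]2(C)C[C@H]1OC(C)=O | target

**Step count**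

Total: 18 steps. Longest linear sequence: 17 steps (steps 1–5 and 7–18); step 6 is a one-step branch.

**Steps most likely to fail**

Step 10. The rhodium may engage the less hindered distal acyl–CH2 bond, after which the rhodacycle can lose CO or undergo β-hydride elimination before the alkyne inserts, so that the fused enone does not form. The equatorial preference at C7 may also be incomplete, because ring B has only one syn-axial hydrogen opposing an axial side chain. The fallback changes both substrate and activation mode. It sets out from β-keto ester 12, whose fully substituted C7 gives a gem-disubstituent bias towards closure of ring B and has no enolisable C7–H. Ketone and alkyne are coupled on zerovalent nickel (Ni(cod)2, PCy3, toluene, 100 °C), where the C–C bond is cleaved by β-carbon elimination from an oxanickelacycle formed by carbonyl–alkyne oxidative cyclisation instead of by oxidative addition. This should give the bicyclic β-keto ester F1. Krapcho dealkoxycarbonylation (LiCl, H2O, DMSO, 130 °C) and NaOMe equilibration then bring the material back to the route at 15.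

Step 7. Proton transfer from the enolisable keto aldehyde to the hindered, fully substituted lithium enolate, or retro-aldol cleavage of the congested aldolate, may lower conversion. The fallback replaces the lithium enolate by a zinc enolate. It sets out from 10, which is brominated at the α-carbon (LiN(i-Pr)2, THF, −78 °C; then CBr4) to the α-bromo ester F2. A Reformatsky reaction of F2 with 7 (activated Zn, THF, 60 °C) uses a weakly basic, aldehyde-selective zinc enolate whose zinc aldolate resists retro-aldol, and comes back to the route at 11.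

Step 14. Acyl transfer to the hindered allylic alcohol next to the C4 methyl may be slow, and during that time the activated β,β-disubstituted acrylic acid can lose its E geometry or deconjugate through a vinylketene.

**Further compounds**

F1 | step 10 | methyl 7-(2,2-dimethoxyethyl)-4,10β-dimethyl-3,8-dioxo-Δ4-octalin-7-carboxylate (both C7 epimers) | COC(=O)C1(CC(OC)OC)CC2=C(C)C(=O)CC[C@]2(C)CC1=O
F2 | step 7 | methyl 2-bromo-2-(2,2-dimethoxyethyl)hex-4-ynoate (racemic) | COC(=O)C(Br)(CC#CC)CC(OC)OC
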